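## Retrosynthetic overview
- Ring C is opened at the O1–C2 bond, giving a fully O‑silylated 2‑aryl‑1‑(2,4,6‑trioxyphenyl)prop‑2‑en‑1‑one. Closing this C–O bond by oxa‑Michael addition and protonating the resulting enolate enantioselectively sets C3 in the last step, so the labile α‑aryl ketone stereocentre meets no later reagent.
- The enone is cut at C3–C4 into a 1‑arylvinyllithium (Shapiro reaction of the ring B methyl ketone) and silylated 2,4,6‑trihydroxybenzaldehyde, followed by alcohol oxidation.
- The ring B ketone is cut at its pyran ring, leading back to 3',4'‑dihydroxyacetophenone by O‑4‑selective tertiary propargylation and propargyl Claisen/oxa‑6π cyclisation.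
- Ring order: rings A and B are bought, the dimethylpyran ring is made first (step 2), and ring C is made last (step 7).

Assumption: the SMILES encodes (3S) (C4 > C2 > aryl > H). (R)‑BINAP is written for step 7, and if a test run gives the (3R) product, (S)‑BINAP is used with nothing else changed. TBS = tert‑butyldimethylsilyl.

## Route

Step 1
Reactants: 1 3',4'-dihydroxyacetophenone; 2 3-chloro-3-methylbut-1-yne
Product: 3 1-[3-hydroxy-4-(2-methylbut-3-yn-2-yloxy)phenyl]ethan-1-one
Conditions: K2CO3 (1.1 equiv), KI (0.2 equiv), CuI (5 mol %), DMF, 60 °C, under argon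
Reagents that add atoms: none
Why: Copper‑assisted Williamson‑type O‑propargylation, in which one equivalent of weak base ionises only the 4‑OH (para to the acetyl group and about two pKa units more acidic than the 3‑OH), so the tertiary propargyl group goes on O‑4, the same control that gives 4‑O‑monoethers of protocatechualdehyde.

Step 2
Reactants: 3 1-[3-hydroxy-4-(2-methylbut-3-yn-2-yloxy)phenyl]ethan-1-one
Product: 5 1-[8-(tert-butyldimethylsilyloxy)-2,2-dimethyl-2H-chromen-6-yl]ethan-1-one, via 6-acetyl-8-hydroxy-2,2-dimethyl-2H-chromene 4 (not isolated)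
Conditions: DMF, 150 °C, 8 h; cool to rt; imidazole (2.5 equiv), TBSCl (1.3 equiv), rt
Reagents that add atoms: tert-butyldimethylsilyl chloride, CC(C)(C)[Si](C)(C)Cl
Why: Aromatic propargyl Claisen rearrangement to the only free ortho carbon, then enolisation, 1,5‑H shift and oxa‑6π electrocyclisation give the 2,2‑dimethylchromene, and standard imidazole silylation in the same DMF solution removes the last acidic proton before the organolithium step.

Step 3
Reactants: 5 1-[8-(tert-butyldimethylsilyloxy)-2,2-dimethyl-2H-chromen-6-yl]ethan-1-one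
Product: 6 (E)-N'-{1-[8-(tert-butyldimethylsilyloxy)-2,2-dimethyl-2H-chromen-6-yl]ethylidene}-2,4,6-triisopropylbenzenesulfonohydrazide
Conditions: 2,4,6-triisopropylbenzenesulfonyl hydrazide (1.05 equiv), pyridinium tosylate (2 mol %), MeCN, rt, 16 h
Reagents that add atoms: 2,4,6-triisopropylbenzenesulfonyl hydrazide, CC(C)c1cc(C(C)C)c(S(=O)(=O)NN)c(C(C)C)c1
Why: Acid‑catalysed hydrazone condensation, using the trisyl group because it cannot be ortho‑lithiated and loses sulfinate at 0 °C, with the (E)‑hydrazone placing N–N syn to the methyl group that must be deprotonated.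

Step 4
Reactants: 7 2,4,6-trihydroxybenzaldehyde
Product: 8 2,4,6-tris(tert-butyldimethylsilyloxy)benzaldehyde
Conditions: TBSCl (4 equiv), imidazole (8 equiv), DMAP (10 mol %), DMF, 40 °C
Reagents that add atoms: tert-butyldimethylsilyl chloride, CC(C)(C)[Si](C)(C)Cl
Why: Exhaustive imidazole/DMAP silylation of phenols, with excess reagent and mild warming also capping the two hydrogen‑bonded ortho hydroxyls.

Step 5
Reactants: 6 (E)-trisylhydrazone of ketone 5; 8 2,4,6-tris(tert-butyldimethylsilyloxy)benzaldehyde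
Product: 10 (±)-2-[8-(tert-butyldimethylsilyloxy)-2,2-dimethyl-2H-chromen-6-yl]-1-[2,4,6-tris(tert-butyldimethylsilyloxy)phenyl]prop-2-en-1-ol, via 1-arylvinyllithium 9 (not isolated)
Conditions: n-BuLi (2.1 equiv), THF, −78 °C then 0 °C (10 min, N2 evolution); 8 (0.9 equiv), −78 °C, 1 h; AcOH/THF quench at −78 °C
Reagents that add atoms: none
Why: Shapiro reaction (hydrazone dianion, loss of sulfinate and N2) gives the 1‑arylvinyllithium, which adds 1,2 to the aldehyde, and the new carbinol centre is racemic and is erased in step 6.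

Step 6
Reactants: 10 (±)-allylic benzylic alcohol
Product: 11 2-[8-(tert-butyldimethylsilyloxy)-2,2-dimethyl-2H-chromen-6-yl]-1-[2,4,6-tris(tert-butyldimethylsilyloxy)phenyl]prop-2-en-1-one
Conditions: activated MnO2 (20 equiv), CH2Cl2, rt; filter, use within a day
Reagents that add atoms: none
Why: MnO2 oxidation of a doubly activated (benzylic and allylic) alcohol under neutral conditions, which spares the silyl ethers, the chromene and the ionisation‑prone carbinol.

Step 7
Reactants: 11 tetra-O-TBS α-aryl enone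
Product: 13 (3S)-5,7-dihydroxy-3-(8-hydroxy-2,2-dimethyl-2H-chromen-6-yl)chroman-4-one (CNP0298948.1), via (3S)-tris-O-TBS-isoflavanone 12 (not isolated)
Conditions: AgF (10 mol %), (R)-BINAP (11 mol %), MeOH (20 equiv), CH2Cl2, −20 °C, dark, 24 h; then Et3N·3HF (3 equiv), THF, 0 °C, 2 h
Reagents that add atoms: none
Why: Proposed new method: a desilylative oxa‑Michael ring closure relayed into an enantioselective protonation, in which fluoride (first turnover) or methoxide (later turnovers) on BINAP‑bound monovalent silver removes the silyl group from an ortho aryl silyl ether whose phenoxide is a good leaving group because of the neighbouring ketone, the resulting BINAP·Ag phenoxide adds 6‑endo‑trig to the unsubstituted enone terminus to form the O1–C2 bond and a ring‑locked BINAP·Ag enolate of a 2‑aryl cyclic ketone, and MeOH protonates C3 of that enolate inside the chiral pocket (setting 3S) while regenerating AgOMe, so the only counter‑ion paired with phenoxide or enolate is chiral and the weakly acidic Et3N·3HF finish should not epimerise C3; the closest known reaction types are the BINAP·AgF‑catalysed enantioselective protonation of trimethylsilyl enol ethers of 2‑aryl cycloalkanones by MeOH and the base‑induced racemic oxa‑Michael closure of 2'‑hydroxy‑α‑methylenedeoxybenzoins to isoflavanones.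

## Compound list
1 | 3',4'-dihydroxyacetophenone | CC(=O)c1ccc(O)c(O)c1 | starting material
2 | 3-chloro-3-methylbut-1-yne | CC(C)(Cl)C#C | starting material
3 | 1-[3-hydroxy-4-(2-methylbut-3-yn-2-yloxy)phenyl]ethan-1-one | CC(=O)c1ccc(OC(C)(C)C#C)c(O)c1 | intermediate
4 | 1-(8-hydroxy-2,2-dimethyl-2H-chromen-6-yl)ethan-1-one (not isolated) | CC(=O)c1cc(O)c2OC(C)(C)C=Cc2c1 | intermediate
5 | 1-[8-(tert-butyldimethylsilyloxy)-2,2-dimethyl-2H-chromen-6-yl]ethan-1-one | CC(=O)c1cc(O[Si](C)(C)C(C)(C)C)c2OC(C)(C)C=Cc2c1 | intermediate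
6 | (E)-2,4,6-triisopropylbenzenesulfonylhydrazone of 5 | C/C(=N\NS(=O)(=O)c1c(C(C)C)cc(C(C)C)cc1C(C)C)c1cc(O[Si](C)(C)C(C)(C)C)c2OC(C)(C)C=Cc2c1 | intermediate
7 | 2,4,6-trihydroxybenzaldehyde | O=Cc1c(O)cc(O)cc1O | starting material
8 | 2,4,6-tris(tert-butyldimethylsilyloxy)benzaldehyde | O=Cc1c(O[Si](C)(C)C(C)(C)C)cc(O[Si](C)(C)C(C)(C)C)cc1O[Si](C)(C)C(C)(C)C | intermediate
9 | {1-[8-(tert-butyldimethylsilyloxy)-2,2-dimethyl-2H-chromen-6-yl]vinyl}lithium (not isolated) | [Li]C(=C)c1cc(O[Si](C)(C)C(C)(C)C)c2OC(C)(C)C=Cc2c1 | intermediate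
10 | (±)-2-[8-(TBSO)-2,2-dimethyl-2H-chromen-6-yl]-1-[2,4,6-tris(TBSO)phenyl]prop-2-en-1-ol | OC(C(=C)c1cc(O[Si](C)(C)C(C)(C)C)c2OC(C)(C)C=Cc2c1)c1c(O[Si](C)(C)C(C)(C)C)cc(O[Si](C)(C)C(C)(C)C)cc1O[Si](C)(C)C(C)(C)C | intermediate
11 | 2-[8-(TBSO)-2,2-dimethyl-2H-chromen-6-yl]-1-[2,4,6-tris(TBSO)phenyl]prop-2-en-1-one | C=C(C(=O)c1c(O[Si](C)(C)C(C)(C)C)cc(O[Si](C)(C)C(C)(C)C)cc1O[Si](C)(C)C(C)(C)C)c1cc(O[Si](C)(C)C(C)(C)C)c2OC(C)(C)C=Cc2c1 | intermediate
12 | (3S)-5,7-bis(TBSO)-3-[8-(TBSO)-2,2-dimethyl-2H-chromen-6-yl]chroman-4-one (not isolated) | CC1(C)C=Cc2cc([C@H]3COc4cc(O[Si](C)(C)C(C)(C)C)cc(O[Si](C)(C)C(C)(C)C)c4C3=O)cc(O[Si](C)(C)C(C)(C)C)c2O1 | intermediate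
13 | (3S)-5,7-dihydroxy-3-(8-hydroxy-2,2-dimethyl-2H-chromen-6-yl)chroman-4-one | CC1(C)C=Cc2cc([C@H]3COc4cc(O)cc(O)c4C3=O)cc(O)c2O1 | target

## Step count and weak points
Total steps: 7. Longest linear sequence: 6 (steps 1, 2, 3, 5, 6, 7).

**Step 7 (the new step).**
- Risks: the TBS ethers may be unmasked too slowly at −20 °C. MeOH may add reversibly to the enone. The phenols released during the reaction may compete as proton donors and lower the ee. Further loss of silyl groups in the first stage does no harm, because all of them are removed in the second stage.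
- Fallback (known chemistry): it sets out from 11. Bu4NF (4.4 equiv) in THF at 0 °C, followed by AcOH, strips all four silyl groups. The free 2'‑phenoxide then closes ring C spontaneously to racemic 5,7-dihydroxy-3-(8-hydroxy-2,2-dimethyl-2H-chromen-6-yl)chroman-4-one F4. Preparative chiral SFC on an amylose tris(3,5‑dimethylphenylcarbamate) phase gives the (3S)‑enantiomer. The unwanted (3R)-5,7-dihydroxy-3-(8-hydroxy-2,2-dimethyl-2H-chromen-6-yl)chroman-4-one F5 is racemised back to F4 with catalytic Et3N in EtOAc and recycled. The fallback comes back to the route at 13.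

**Step 5.**
- Risks: the lithium alkoxide sits between two ortho silyloxy groups. It can take over a silyl group (O‑to‑O migration) and then expel silanolate to an ortho‑quinone methide, which would cyclise to the isoflav‑3‑ene. The vinyllithium can also be protonated by THF at 0 °C.
- Fallback: it sets out from 5. KN(SiMe3)2 and PhNTf2 in THF at −78 °C give 1-[8-(tert-butyldimethylsilyloxy)-2,2-dimethyl-2H-chromen-6-yl]vinyl trifluoromethanesulfonate F3. This is coupled with 8 under Nozaki–Hiyama–Kishi conditions (CrCl2 4 equiv, NiCl2 2 mol %, DMF, rt). The trivalent chromium alkoxide formed is too weakly nucleophilic to pull over a silyl group. The fallback comes back to the route at 10.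

**Step 1.**
- Risks: O‑3 alkylation or bis‑alkylation may occur, and the catechol may bind the copper catalyst.
- Fallback: it sets out from 2, which alkylates commercial acetovanillone (CC(=O)c1ccc(O)c(OC)c1), whose only free hydroxyl is O‑4, under the same base system. This gives 1-[3-methoxy-4-(2-methylbut-3-yn-2-yloxy)phenyl]ethan-1-one F1. Heating in DMF at 150 °C gives 1-(8-methoxy-2,2-dimethyl-2H-chromen-6-yl)ethan-1-one F2. NaSEt in DMF at 110 °C then cleaves the methyl ether by SN2 attack at methyl, which the tertiary pyran C–O bond cannot undergo. Regiochemistry is thus fixed by the purchased methyl ether instead of by pKa control. The fallback comes back to the route at 4, which is silylated as in step 2.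

## Further compounds
F1 | step 1 | 1-[3-methoxy-4-(2-methylbut-3-yn-2-yloxy)phenyl]ethan-1-one | CC(=O)c1ccc(OC(C)(C)C#C)c(OC)c1
F2 | step 1 | 1-(8-methoxy-2,2-dimethyl-2H-chromen-6-yl)ethan-1-one | CC(=O)c1cc(OC)c2OC(C)(C)C=Cc2c1
F3 | step 5 | 1-[8-(tert-butyldimethylsilyloxy)-2,2-dimethyl-2H-chromen-6-yl]vinyl trifluoromethanesulfonate | C=C(OS(=O)(=O)C(F)(F)F)c1cc(O[Si](C)(C)C(C)(C)C)c2OC(C)(C)C=Cc2c1
F4 | step 7 | racemic 5,7-dihydroxy-3-(8-hydroxy-2,2-dimethyl-2H-chromen-6-yl)chroman-4-one | CC1(C)C=Cc2cc(C3COc4cc(O)cc(O)c4C3=O)cc(O)c2O1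
F5 | step 7 | (3R)-5,7-dihydroxy-3-(8-hydroxy-2,2-dimethyl-2H-chromen-6-yl)chroman-4-one | CC1(C)C=Cc2cc([C@@H]3COc4cc(O)cc(O)c4C3=O)cc(O)c2O1
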